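**Plan**

Atom labels (O1, C2, C3, C8 and so on) are those of the chromen-4-one core of the target; ring A is the phloroglucinol ring, ring B the 4-hydroxyphenyl ring, ring C the pyranone.
Feature used: C2–C3 ties an aroyl carbon to the α-carbon of an aryl ketone that already bears O3, and O1, the phenol oxygen beside the quaternary carbon on C8, can hold that aroyl group as an ester first.
Cuts, in retrosynthetic order: the four O–CH2OMe acetals; O1–C2 and C2–C3 of ring C (back to the O1 benzoate 14); the O1–acyl bond (ketone 9 plus acid chloride 13); C3–C4 (aldehyde 5 plus an alkoxymethyllithium); C8–CMe2 (aryl prenyl ether 3).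
Forward: ring A is bought as 2,4,6-trihydroxybenzaldehyde; the 1,1-dimethylallyl group arrives by a Claisen shift from O7, the C3 unit by organolithium addition and oxidation, ring B by esterification at O1, and ring C closes last by acyl transfer and cyclodehydration.
Stereochemistry: the target has no stereocentre; the carbinol centre of 8 and the centres of 15 and 16 form without control and are erased on the way.

Key step: step 10

**Route**

Step 1
Reactants: 1 2,4,6-trihydroxybenzaldehyde; 2 1-bromo-3-methylbut-2-ene (prenyl bromide)
Product: 3 2,6-dihydroxy-4-[(3-methylbut-2-en-1-yl)oxy]benzaldehyde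
Conditions: 2 (1.0 equiv), K2CO3 (1.0 equiv), DMF, 0 °C → rt
Reagents that add atoms: none
Why: Williamson ether synthesis under weak-base control: the hydroxyl para to the formyl group is the most acidic of the three and is never engaged in the hydrogen bond to the carbonyl, so with one equivalent each of K2CO3 and bromide in a dipolar aprotic solvent the mono-ether at O7 should dominate over C-alkylation and double alkylation.

Step 2
Reactants: 3 2,6-dihydroxy-4-[(3-methylbut-2-en-1-yl)oxy]benzaldehyde
Product: 4 2,4,6-trihydroxy-3-(2-methylbut-3-en-2-yl)benzaldehyde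
Conditions: EtOH–H2O (4:1), 130 °C, sealed tube
Reagents that add atoms: none
Why: Aromatic Claisen rearrangement followed by tautomerisation: the two ortho positions are equivalent by symmetry, the para carbon carries the formyl group so a Cope relay has no productive outlet, and the protic medium both speeds the [3,3] shift and quickly enolises the dienone to the phenol bearing the 1,1-dimethylallyl group.

Step 3
Reactants: 4 2,4,6-trihydroxy-3-(2-methylbut-3-en-2-yl)benzaldehyde
Product: 5 2-hydroxy-4,6-bis(methoxymethoxy)-3-(2-methylbut-3-en-2-yl)benzaldehyde
Conditions: MOMCl (2.2 equiv), i-Pr2NEt (3 equiv), CH2Cl2, 0 °C → rt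
Reagents that add atoms: chloromethyl methyl ether (MOMCl), COCCl
Why: O-alkylation with an α-chloro ether (MOM protection) under amine base is selective here because the hydroxyl between the formyl group and the quaternary carbon is held in the hydrogen bond to the carbonyl and shielded on both sides, so whichever of the other two hydroxyls reacts first the second acetal also goes to an open oxygen and O1–H is the one left free.

Step 4
Reactants: 5 2-hydroxy-4,6-bis(methoxymethoxy)-3-(2-methylbut-3-en-2-yl)benzaldehyde; 6 tributyl[(methoxymethoxy)methyl]stannane
Product: 8 2-[1-hydroxy-2-(methoxymethoxy)ethyl]-3,5-bis(methoxymethoxy)-6-(2-methylbut-3-en-2-yl)phenol (racemic), via (methoxymethoxy)methyllithium 7 (not isolated)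
Conditions: 6 (2.4 equiv), n-BuLi (2.3 equiv), THF, −78 °C; then 5, −78 → −40 °C; H2O
Reagents that add atoms: none
Why: Tin–lithium exchange gives the α-alkoxymethyllithium 7, of which one equivalent is spent on the phenol proton and the next adds 1,2 to the formyl group (organolithium addition to an aldehyde), the new carbinol centre forming as the racemate without consequence because step 5 erases it.

Step 5
Reactants: 8 2-[1-hydroxy-2-(methoxymethoxy)ethyl]-3,5-bis(methoxymethoxy)-6-(2-methylbut-3-en-2-yl)phenol
Product: 9 1-[2-hydroxy-4,6-bis(methoxymethoxy)-3-(2-methylbut-3-en-2-yl)phenyl]-2-(methoxymethoxy)ethan-1-one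
Conditions: activated MnO2 (15 equiv), CH2Cl2, rt
Reagents that add atoms: none
Why: Oxidation of a benzylic alcohol with MnO2, which is selective for the activated carbinol and is routinely used to turn o-hydroxybenzyl alcohols into o-hydroxyaryl carbonyl compounds, should leave the acetals and the terminal alkene untouched and give a ketone stabilised by the hydrogen bond from O1–H.

Step 6
Reactants: 10 methyl 4-hydroxybenzoate
Product: 11 methyl 4-(methoxymethoxy)benzoate
Conditions: MOMCl (1.3 equiv), i-Pr2NEt (2 equiv), CH2Cl2, 0 °C → rt
Reagents that add atoms: chloromethyl methyl ether (MOMCl), COCCl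
Why: MOM protection of an unhindered, fairly acidic phenol by O-alkylation with the α-chloro ether under amine base is routine and the methyl ester is inert to it.

Step 7
Reactants: 11 methyl 4-(methoxymethoxy)benzoate
Product: 12 4-(methoxymethoxy)benzoic acid
Conditions: LiOH·H2O (3 equiv), THF–MeOH–H2O, rt; then cold 1 M HCl to pH 4
Reagents that add atoms: lithium hydroxide (LiOH), [Li+].[OH-]
Why: Saponification (acyl–oxygen cleavage by hydroxide) frees the acid while the aryl acetal, stable to base, survives the brief cold acidification to pH 4.

Step 8
Reactants: 12 4-(methoxymethoxy)benzoic acid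
Product: 13 4-(methoxymethoxy)benzoyl chloride
Conditions: 1-chloro-N,N,2-trimethylprop-1-en-1-amine (1.1 equiv), CH2Cl2, 0 °C → rt; evaporate, use crude
Reagents that add atoms: 1-chloro-N,N,2-trimethylprop-1-en-1-amine, CC(C)=C(Cl)N(C)C
Why: Acid chloride formation with an α-chloroenamine proceeds through an acyloxyiminium chloride under neutral conditions and releases an amide instead of HCl, so the acid-labile aryl acetal should come through intact.

Step 9
Reactants: 9 1-[2-hydroxy-4,6-bis(methoxymethoxy)-3-(2-methylbut-3-en-2-yl)phenyl]-2-(methoxymethoxy)ethan-1-one; 13 4-(methoxymethoxy)benzoyl chloride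
Product: 14 2-[2-(methoxymethoxy)acetyl]-3,5-bis(methoxymethoxy)-6-(2-methylbut-3-en-2-yl)phenyl 4-(methoxymethoxy)benzoate
Conditions: 13 (1.5 equiv), Et3N (3 equiv), DMAP (0.3 equiv), CH2Cl2, 0 °C → rt
Reagents that add atoms: none
Why: DMAP-catalysed O-acylation through the N-acylpyridinium ion is strong enough for a hydrogen-bonded, flanked phenol, and since O1–H is the only hydroxyl in 9 the aroyl group can only land there while the amine base is too weak to enolise the ketone.

Step 10
Reactants: 14 2-[2-(methoxymethoxy)acetyl]-3,5-bis(methoxymethoxy)-6-(2-methylbut-3-en-2-yl)phenyl 4-(methoxymethoxy)benzoate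
Product: 17 3,5,7-tris(methoxymethoxy)-2-[4-(methoxymethoxy)phenyl]-8-(2-methylbut-3-en-2-yl)-4H-chromen-4-one, via 1,3-diketone 15 (not isolated), via cyclic hemiketal 16 (not isolated)
Conditions: LiN(SiMe3)2 (3.0 equiv), THF, −78 → 0 °C; AcOH quench, evaporate; NaOAc, AcOH, 70 °C
Reagents that add atoms: none
Why: LiN(SiMe3)2 removes a proton from the CH2 between the ketone and the acetal oxygen, and the enolate carbon (C3) attacks the carbonyl of the benzoate on O1 (C2) through a six-membered cyclic tetrahedral intermediate that opens by expelling the O1 phenoxide, leaving the doubly deprotonated 1,3-diketone 15. This is the Baker–Venkataraman rearrangement, the established way from 2-aroyloxy-ω-alkoxyacetophenones to 3-alkoxyflavones. On acidification the O1 phenol adds back to the aroyl carbonyl in a 6-exo-trig closure to give hemiketal 16, and acetate-buffered loss of water across C2–C3 completes ring C as the pyranone. No stereocentre is created that lasts, since the centres of 15 and 16 vanish on dehydration. The step needs C- over O-acyl transfer and closure toward C8 only: the first is thermodynamic, the diketonate being the sink and the crowded O1 ester being relieved of strain, and the second is built in because the aroyl group is delivered from O1 while O5 is capped as its acetal. The buffer is there to keep the four acetals, and a product that had lost one of them, most likely at O5, would still converge on 18 in step 11.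

Step 11
Reactants: 17 3,5,7-tris(methoxymethoxy)-2-[4-(methoxymethoxy)phenyl]-8-(2-methylbut-3-en-2-yl)-4H-chromen-4-one
Product: 18 3,5,7-trihydroxy-2-(4-hydroxyphenyl)-8-(2-methylbut-3-en-2-yl)-4H-chromen-4-one
Conditions: HCl (1.25 M in MeOH), THF, 40 °C
Reagents that add atoms: none
Why: Acid-catalysed acetal exchange with methanol removes the enol and aryl MOM ethers as dimethoxymethane, while the monosubstituted alkene on a quaternary carbon is protonated far more slowly than an acetal oxygen under dilute methanolic acid, so the 1,1-dimethylallyl group should survive next to the freed O7–H.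

**Compound list**

1 | 2,4,6-trihydroxybenzaldehyde | O=Cc1c(O)cc(O)cc1O | starting material
2 | 1-bromo-3-methylbut-2-ene (prenyl bromide) | CC(C)=CCBr | starting material
3 | 2,6-dihydroxy-4-[(3-methylbut-2-en-1-yl)oxy]benzaldehyde | O=Cc1c(O)cc(OCC=C(C)C)cc1O | intermediate
4 | 2,4,6-trihydroxy-3-(2-methylbut-3-en-2-yl)benzaldehyde | O=Cc1c(O)c(C(C)(C)C=C)c(O)cc1O | intermediate
5 | 2-hydroxy-4,6-bis(methoxymethoxy)-3-(2-methylbut-3-en-2-yl)benzaldehyde | O=Cc1c(O)c(C(C)(C)C=C)c(OCOC)cc1OCOC | intermediate
6 | tributyl[(methoxymethoxy)methyl]stannane | CCCC[Sn](CCCC)(CCCC)COCOC | starting material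
7 | (methoxymethoxy)methyllithium (not isolated) | [Li]COCOC | intermediate
8 | 2-[1-hydroxy-2-(methoxymethoxy)ethyl]-3,5-bis(methoxymethoxy)-6-(2-methylbut-3-en-2-yl)phenol, racemic | COCOCC(O)c1c(O)c(C(C)(C)C=C)c(OCOC)cc1OCOC | intermediate
9 | 1-[2-hydroxy-4,6-bis(methoxymethoxy)-3-(2-methylbut-3-en-2-yl)phenyl]-2-(methoxymethoxy)ethan-1-one | COCOCC(=O)c1c(O)c(C(C)(C)C=C)c(OCOC)cc1OCOC | intermediate
10 | methyl 4-hydroxybenzoate | COC(=O)c1ccc(O)cc1 | starting material
11 | methyl 4-(methoxymethoxy)benzoate | COCOc1ccc(C(=O)OC)cc1 | intermediate
12 | 4-(methoxymethoxy)benzoic acid | COCOc1ccc(C(=O)O)cc1 | intermediate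
13 | 4-(methoxymethoxy)benzoyl chloride | COCOc1ccc(C(=O)Cl)cc1 | intermediate
14 | 2-[2-(methoxymethoxy)acetyl]-3,5-bis(methoxymethoxy)-6-(2-methylbut-3-en-2-yl)phenyl 4-(methoxymethoxy)benzoate | COCOCC(=O)c1c(OCOC)cc(OCOC)c(C(C)(C)C=C)c1OC(=O)c1ccc(OCOC)cc1 | intermediate
15 | 1-[2-hydroxy-4,6-bis(methoxymethoxy)-3-(2-methylbut-3-en-2-yl)phenyl]-2-(methoxymethoxy)-3-[4-(methoxymethoxy)phenyl]propane-1,3-dione, racemic (not isolated) | COCOC(C(=O)c1ccc(OCOC)cc1)C(=O)c1c(O)c(C(C)(C)C=C)c(OCOC)cc1OCOC | intermediate
16 | 2-hydroxy-3,5,7-tris(methoxymethoxy)-2-[4-(methoxymethoxy)phenyl]-8-(2-methylbut-3-en-2-yl)-2,3-dihydro-4H-chromen-4-one, mixture of racemic diastereomers (not isolated) | C=CC(C)(C)c1c(OCOC)cc(OCOC)c2c1OC(O)(c1ccc(OCOC)cc1)C(OCOC)C2=O | intermediate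
17 | 3,5,7-tris(methoxymethoxy)-2-[4-(methoxymethoxy)phenyl]-8-(2-methylbut-3-en-2-yl)-4H-chromen-4-one | C=CC(C)(C)c1c(OCOC)cc(OCOC)c2c(=O)c(OCOC)c(-c3ccc(OCOC)cc3)oc12 | intermediate
18 | 3,5,7-trihydroxy-2-(4-hydroxyphenyl)-8-(2-methylbut-3-en-2-yl)-4H-chromen-4-one | C=CC(C)(C)c1c(O)cc(O)c2c(=O)c(O)c(-c3ccc(O)cc3)oc12 | target

**Step count**

Total steps: 11. Longest linear sequence: 8 steps (steps 1, 2, 3, 4, 5, 9, 10, 11, from 1 to 18). Steps 6–8 are the three-step side branch to acid chloride 13.

**Steps most likely to fail**

Step 2. The unprotected polyphenolic aldehyde may lose its formyl group or condense with itself in hot aqueous ethanol. The rearranged phenol may also react further before conversion is complete, by addition of a flanking hydroxyl to the alkene or by an abnormal Claisen shift. The fallback rearranges a masked substrate in an aprotic medium and sets out from 3. Both hydroxyls are capped (NaH, MOMCl, DMF) to give 2,6-bis(methoxymethoxy)-4-[(3-methylbut-2-en-1-yl)oxy]benzaldehyde F1. This is heated in N,N-diethylaniline at 190 °C and should give 4-hydroxy-2,6-bis(methoxymethoxy)-3-(2-methylbut-3-en-2-yl)benzaldehyde F2, the amine tautomerising the dienone. The two acetals of F2, both activated by the neighbouring formyl group, are then removed with methanolic HCl at rt, and the fallback comes back to the route at 4.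

Step 9. Acylation of an oxygen that is hydrogen-bonded and flanked by a quaternary carbon and an acyl group may be slow. Hydrolysis of the acid chloride or enolate formation would then take over if the reaction is forced with stronger base. The fallback forms C2–C3 directly by intermolecular C-aroylation and sets out from 9 and 13. Ketone 9 is converted with LiN(SiMe3)2 (3.5 equiv, THF, −78 °C) into its phenoxide–enolate dianion and 13 is added; the enolate carbon, the more nucleophilic and less shielded site, should be acylated. The fallback comes back to the route at diketone 15, which is isolated after an AcOH quench and cyclodehydrated to 17 as in step 10. No compound outside the list is made (F0).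

Step 10. Acetal groups may be lost unevenly in warm acetic acid during the cyclodehydration, giving a mixture of partly deprotected flavones that is hard to purify. The fallback merges ring closure with deprotection and sets out from 14. The base stage is run as written and diketone 15 is isolated after the AcOH quench. Treatment with HCl (1.25 M in MeOH) at 50 °C should then effect acid-catalysed cyclodehydration and removal of all four acetals in one operation. Compound 17 is skipped and the fallback comes back to the route at 18. No compound outside the list is made (F0).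

**Further compounds**

F1 | step 2 | 2,6-bis(methoxymethoxy)-4-[(3-methylbut-2-en-1-yl)oxy]benzaldehyde | CC(C)=CCOc1cc(OCOC)c(C=O)c(OCOC)c1
F2 | step 2 | 4-hydroxy-2,6-bis(methoxymethoxy)-3-(2-methylbut-3-en-2-yl)benzaldehyde | C=CC(C)(C)c1c(O)cc(OCOC)c(C=O)c1OCOC
F0 | step 9 | none | none
F0 | step 10 | none | none
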